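Readings and results come from a simulation for an exercise; scatter was added.

Multiply the catalyst by the time.

| setting | elm | birch | alder | cedar | ash |
|---|---|---|---|---|---|
| starting material | 150 mM | 75.0 mM | 150 mM | 150 mM | 450 mM |
| partner | 450 mM | 375 mM | 450 mM | 450 mM | 450 mM |
| catalyst | 12.0 mM | 12.0 mM | 12.0 mM | 36.0 mM | 36.0 mM |
| target |  |  | 45.0 mM |  |  |
| time |  |  |  |  | 34 min |

| run | time / min | [target] / mM |
|---|---|---|
| elm run | 1.5 | 5.7 |
| elm run | 4.6 | 10.4 |
| elm run | 8.8 | 15.8 |
| elm run | 14 | 24.5 |
| elm run | 20 | 35.5 |
| elm run | 27 | 46.5 |
| elm run | 34 | 57.6 |
| birch run | 1.5 | 0.3 |
| birch run | 4.6 | 5.4 |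
| birch run | 8.8 | 8.4 |
| birch run | 14 | 16.5 |
| birch run | 20 | 20.0 |
| birch run | 27 | 28.7 |
| birch run | 34 | 38.4 |
| alder run | 1.5 | 48.2 |
| alder run | 4.6 | 52.1 |
| alder run | 8.8 | 62.4 |
| alder run | 14 | 69.6 |
| alder run | 20 | 80.6 |
| alder run | 27 | 91.9 |
| alder run | 34 | 103.4 |
| cedar run | 1.5 | 8.4 |
| cedar run | 4.6 | 22.4 |
| cedar run | 8.8 | 43.9 |
| cedar run | 14 | 64.1 |
| cedar run | 20 | 83.4 |
| cedar run | 27 | 106.3 |
| cedar run | 34 | 118.3 |

(standard deviation of a reading: 2 mM)

- the exponent of [catalyst] in the starting rate at the charge of the elm run (at the point where two percent of the starting material have become target)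
- the birch run starts with 75.0 mM less of starting material and of partner than the elm run, and with no target. Compared where both hold the same amount of starting material, once fifteen percent of what the birch run was charged with has turned into target, is the birch run faster, slower or alike (within a tenth)?
- target in the ash run at 34 min, as a share of the starting material charged

- Overall: starting material + partner -> target, with catalyst as catalyst.
- Constant volume, constant temperature.
- A reading of a species includes what of it is bound.
- "The second partner" is partner.
- An order is taken over about fifteen percent of the charge, up and down.

The elm run made 57.6 mM of target by 34 min with c(catalyst) at 12.0 mM, which gives 0.141 /min. This is the average turnover rate (turnover frequency), target made divided by catalyst-time, where catalyst-time is c(catalyst) multiplied by time. If catalyst-time works as the flask's clock, equal catalyst-time on equal charges must give equal target.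

The table can test that row against row. The cedar run holds 3.00 times the catalyst of the elm run, so its row at 4.6 min belongs beside elm's at 14 min, and its row at 8.8 min beside elm's at 27 min. These read 22.4 mM against 24.5 mM, then 43.9 mM against 46.5 mM, gaps about the size of the scatter. The exponent of the catalyst therefore reads near one.

The alder run, charged with 45.0 mM of target, has gained 58.4 mM by 34 min, against 57.6 mM in the elm run, so added target leaves the clock running.

The cedar run passes 75.0 mM of target between its readings at 14 min and 20 min, at about 17.4 min on a straight line between them, and from there it holds the birch charge of starting material and partner. By 27 min it has spent 20.8 M·s more catalyst-time and gained 31.3 mM. The birch run gives 28.7 mM after 19.4 M·s and 38.4 mM after 24.5 M·s, so the gain of the cedar run falls between these readings, as its catalyst-time does, and the two runs read alike.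

The ash run has 73.44 M·s of catalyst-time. At elm's turnover rate that gives 38.4% of its charge. The birch run, with half of elm's starting material and with 375 mM of partner, turned over at 0.0941 /min, slower by a factor of 1.50. One more such factor, as a rough estimate, gives 57.6%. The ash run holds 450 mM of partner for 450 mM of starting material, so its partner falls as target forms, and this reckoning leans towards the low end of that span.

The forecast gives an exponent of 1 (0.85 to 1.15), the answer alike, and 40% (30% to 50%), with the rate “slowed somewhat as partner depletes”. Its 40% lies inside that span, lower than the 57.6% at its top.

The flask gives 0.98, alike and 42.6%.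

    catalyst + starting material ⇌ catalyst-substrate complex, settled at all times (15.20 /M)
    catalyst-substrate complex + partner ⇌ ternary complex, settled at all times (5.230 /M)
    ternary complex → target + catalyst (0.8400 /min)
    2 partner ⇌ idle reagent dimer, settled at all times (13.90 /M)
    starting material + partner ⇌ idle substrate-reagent adduct, settled at all times (17.50 /M)

The ash run made 191 mM in its 73.4 M·s of catalyst-time, a turnover rate of 0.156 /min, a little above elm's 0.141 /min. The same clock reads the alder run, whose target made reaches half of its starting material at 48.1 min, a catalyst-time of 34.6 M·s, against 36.6 M·s in the cedar run. Ash stays at 42.6% because partner is held in the idle substrate-reagent adduct and the idle reagent dimer: without the adduct it reaches 59.8%, and without the dimer 57.8%.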